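The vessel in Thursday's is closed, so nothing leaves it, and the first question is how its charge divides. Your hunch for the best flask is Thursday's and so is mine, but your quick number should start from the protic impurity, not the heat.

the same everywhere: starting material 0.10 M
- epsilon: protic impurity 0.020 M; temperature 75 °C; run made earlier
- theta: protic impurity 0.045 M; temperature 110 °C; run made earlier
- Thursday's: protic impurity 0.0300 M; temperature 140 °C; time 25 h
- Wednesday's: protic impurity 0.0300 M; temperature 80 °C; time 25 h
- Monday's: protic impurity 0.0300 M; at 80 °C until 8.0 h, from then on at 140 °C; time 25 h
- Friday's: protic impurity 0.0300 M; temperature 110 °C; time 25 h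

| run | time / h | product / % | starting material / % |
|---|---|---|---|
| epsilon | 120 | 4.3 | 38.4 |
| epsilon | 240 | 13.2 | 19.5 |
| epsilon | 360 | 19.8 | 9.4 |
| epsilon | 480 | 24.4 | 6.5 |
| epsilon | 600 | 26.6 | 3.2 |
| theta | 8.00 | 10.3 | 7.6 |
| theta | 20.0 | 20.5 | 2.2 |
| theta | 40.0 | 25.1 | 1.4 |
| theta | 48.0 | 25.9 | 1.1 |
| theta | 120 | 32.8 | 0.5 |

(standard deviation of a reading: 0.5 percentage points)

- in percentages every species weighs as the starting material in it: one homo dimer counts as two
- the analysis behind the earlier runs scatters by 0.5 percentage points, standard deviation
- steps that have been proposed: starting material -> intermediate; intermediate -> product; starting material <-> dormant form; starting material + protic impurity -> quenched substrate; 2 starting material -> homo dimer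

- the flask with the highest amount of product, in percent of the starting material charged ("all alike" if they lie within 1.5 percentage points) (Thursday's / Wednesday's / Monday's / Friday's / all alike)
- final product, as a percentage of the starting material charged, in Thursday's
- final product, as a percentage of the starting material charged, in Wednesday's
- final product, as a percentage of the starting material charged, in Monday's
- final product, as a percentage of the starting material charged, in Friday's

Each protic impurity takes one starting material into quenched substrate, and no proposed step takes that further. One minus [protic impurity]/[starting material] as charged, here 70.0 %, is what I call the impurity ceiling: the share of the charge that can still reach product once the impurity, the limiting reagent of the quench, has been used up. Thursday's, Wednesday's, Monday's and Friday's have the same charges, so they share this ceiling.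

Theta has a ceiling of 55.0 %, and its 32.8 % of product after 120 h is 59.6 % of that. For the clock, starting material read 9.4 % after 360 h at 75 °C in epsilon and 7.6 % after 8.00 h at 110 °C in theta, roughly a stretch of 45.0 in time, though these two runs differ in protic impurity as well as in temperature. Thursday's needs a stretch of 4.80 for its 25 h to cover theta's 120 h, and I expect it to get that, so I take the same share of the ceiling as my low estimate, 41.7 %. The stretch read between epsilon and theta is larger than the one needed, so I commit to midway between that estimate and the ceiling, 55.9 %. Monday's has 17.0 h at 140 °C, so I put it under Thursday's. Friday's should lie near theta's 20.5 % to 25.1 %. Wednesday's should stay under the 4.3 % that epsilon read after 120 h.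

The forecast names Thursday's, with 44 % for Thursday's, 1 % for Wednesday's, 42 % for Monday's and 28 % for Friday's, holding that at 140 °C “everything finishes”, and my Thursday's figure stands above it.

Thursday's holds the most product, 59.3 %, against Monday's 53.4 %, Friday's 27.8 % and Wednesday's 0.803 %.

    starting material → intermediate (k = 0.0846 h⁻¹, Ea = 114 kJ mol⁻¹)
    intermediate → product (k = 0.176 h⁻¹, Ea = 109 kJ mol⁻¹)
    starting material ⇌ dormant form (K = 11.4, k = 0.123 h⁻¹, Ea = 115 kJ mol⁻¹, ΔH = −7.00 kJ mol⁻¹)
    starting material + protic impurity → quenched substrate (k = 17.2 M⁻¹ h⁻¹, Ea = 68.0 kJ mol⁻¹)
    2 starting material → homo dimer (k = 0.129 M⁻¹ h⁻¹, Ea = 106 kJ mol⁻¹)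
    (constants at 110 °C)

At 25.0 h Thursday's still holds 7.04 % as dormant form, and left for 250 h its product reads 66.8 %, under the ceiling of 70.0 %. The neighbour of Thursday's charged with 0.051 M of protic impurity has a ceiling of 49.0 %, and at 25.0 h its product stands below that, at 43.5 %.

The readings are calculated on assumed constants.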